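**Retrosynthetic overview**

1. Target ⇒ (acidic methanolysis of a C2 sulfate monoester and a C7 acetate) ⇒ double SN2 delivery of benzoate to C3 and C6 of a cyclohex-4-ene carrying two α-face leaving groups: a C1–C6 oxirane and a C2/C3 cyclic sulfate. This is a stable stand-in for a syn-arene dioxide, the kind of intermediate invoked in the biogenesis of these benzoates.
2. That bis-electrophile ⇒ cyclic sulfation and hydroxyl-directed syn epoxidation of the cis-2,3-dihydrodiol of benzyl acetate.
3. The cis-dihydrodiol ⇒ benzyl acetate + O2 with toluene dioxygenase. This step fixes the absolute configuration (C2 kept, C3 later inverted; C1 and C6 follow by substrate control).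
4. Ring order: the carbocycle is the benzene ring of benzyl acetate, dearomatised in step 1. The oxirane (step 2) and the dioxathiolane (step 3) are temporary rings, both opened in step 4.

Assumption: benzyl acetate is taken to be oxidised by toluene dioxygenase with the same regio- and enantioselectivity as toluene.

Locants are those of the target throughout (C1 carries C7; C2, C3; C4=C5; C6). α is the face of the C2 oxygen, β the opposite face.

**Step 1**
Reactants: 1 benzyl acetate
Product: 2 [(5S,6R)-5,6-dihydroxycyclohexa-1,3-dien-1-yl]methyl acetate (cis-diol; C2–OH and C3–OH both α; diene C4=C5/C6=C1)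
Conditions: E. coli JM109(pDTG601A) whole cells (toluene dioxygenase), air, glucose, IPTG, pH 7 buffer, 30 °C; EtOAc extraction
Reagents that add atoms: dioxygen (O=O)
Why: Enzymatic arene cis-dihydroxylation by a Rieske dioxygenase delivers both oxygens of O2 to one face of the ring bond next to the substituent, as with toluene, setting C2 (R, kept) and C3 (S, inverted in step 4) in high ee, and this strain is known to leave ester side chains intact.

**Step 2**
Reactants: 2 [(5S,6R)-5,6-dihydroxycyclohexa-1,3-dien-1-yl]methyl acetate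
Product: 3 [(1S,2S,3S,6R)-2,3-dihydroxy-7-oxabicyclo[4.1.0]hept-4-en-1-yl]methyl acetate (C1–C6 α-epoxide, cis to both hydroxyls)
Conditions: VO(acac)2 (5 mol%), t-BuOOH (1.2 equiv), CH2Cl2, 0 °C
Reagents that add atoms: tert-butyl hydroperoxide (CC(C)(C)OO)
Why: Hydroxyl-directed vanadium-catalysed epoxidation, in which A(1,2) strain from the CH2OAc group holds the C2–OH pseudoaxial (the geometry from which a vanadate ester transfers oxygen fastest), so the trisubstituted C1=C6 bond is epoxidised on the face of the C2–OH, setting C1 and C6 α, while C4=C5 next to the pseudoequatorial C3–OH is left.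

**Step 3**
Reactants: 3 [(1S,2S,3S,6R)-2,3-dihydroxy-7-oxabicyclo[4.1.0]hept-4-en-1-yl]methyl acetate
Product: 5 C2/C3 cyclic sulfate of the epoxy diol (1,3,2-dioxathiolane 2,2-dioxide fused at C2–C3 on the α face; C1–C6 α-epoxide, C4=C5 and C7 acetate unchanged), via cyclic sulfite 4 (not isolated)
Conditions: SOCl2, Et3N, CH2Cl2, 0 °C; aqueous wash, solvent switch; RuCl3·xH2O (0.1 mol%), NaIO4, MeCN–H2O, 0 °C, 10 min
Reagents that add atoms: thionyl chloride (O=S(Cl)Cl); sodium periodate ([Na+].[O-]I(=O)(=O)=O)
Why: Gao–Sharpless cyclic sulfate synthesis, in which the cis-diol closes to the five-membered sulfite and Ru(VIII) oxidises sulfur within minutes, faster than it attacks a ring alkene deactivated by two allylic C–O bonds; no C–O bond is broken, so all four stereocentres are kept.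

**Step 4**
Reactants: 5 C2/C3 cyclic sulfate of the epoxy diol; 6 tetrabutylammonium benzoate; 7 benzoic acid
Product: 11 (1S,2S,3R,6S)-1-(hydroxymethyl)cyclohex-4-ene-1,2,3,6-tetrol 3,6-dibenzoate (target), via epoxy sulfate salt 8 (not isolated), via dibenzoate sulfate salt 9 (not isolated), via acetate 10 (not isolated)
Conditions: 6 (1.5 equiv), DMF, 0 °C → rt; add 7 (3 equiv), 60 °C; concentrate; HCl (1.25 M in MeOH), 0 °C → rt
Reagents that add atoms: none
Why: Two successive SN2 openings by benzoate at allylic carbons, each with inversion: first the cyclic sulfate at C3 (C2 is neopentyl-like), then the vinyl oxirane at secondary C6 rather than tertiary C1 (carboxylate/carboxylic acid epoxide opening), placing both benzoates β, after which acid-catalysed methanolysis cleaves the C2 sulfate monoester at S–O (retention) and transesterifies the primary acetate much faster than the two secondary benzoates.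

**Compound list**

1 | benzyl acetate | CC(=O)OCc1ccccc1 | starting material
2 | [(5S,6R)-5,6-dihydroxycyclohexa-1,3-dien-1-yl]methyl acetate | O[C@H]1C=CC=C(COC(C)=O)[C@H]1O | intermediate
3 | [(1S,2S,3S,6R)-2,3-dihydroxy-7-oxabicyclo[4.1.0]hept-4-en-1-yl]methyl acetate | O[C@H]1C=C[C@H]2O[C@@]2(COC(C)=O)[C@H]1O | intermediate
4 | C2/C3 cyclic sulfite of 3 (α-fused 1,3,2-dioxathiolane 2-oxide, mixture at sulfur; other centres as in 3) | O=S1O[C@H]2C=C[C@H]3O[C@@]3(COC(C)=O)[C@H]2O1 | intermediate
5 | C2/C3 cyclic sulfate of 3 (α-fused 1,3,2-dioxathiolane 2,2-dioxide; C1–C6 α-epoxide; centres as in 3) | O=S1(=O)O[C@H]2C=C[C@H]3O[C@@]3(COC(C)=O)[C@H]2O1 | intermediate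
6 | tetrabutylammonium benzoate | CCCC[N+](CCCC)(CCCC)CCCC.[O-]C(=O)c1ccccc1 | starting material
7 | benzoic acid | OC(=O)c1ccccc1 | starting material
8 | tetrabutylammonium salt of the C2 α-sulfate monoester with C3 β-benzoate, C1–C6 α-epoxide and C7 acetate | CCCC[N+](CCCC)(CCCC)CCCC.O=C(c1ccccc1)O[C@@H]1C=C[C@H]2O[C@@]2(COC(C)=O)[C@H]1OS(=O)(=O)[O-] | intermediate
9 | tetrabutylammonium salt of the C2 α-sulfate monoester with C3 and C6 β-benzoates, C1 α-OH and C7 acetate | CCCC[N+](CCCC)(CCCC)CCCC.O=C(c1ccccc1)O[C@@H]1C=C[C@H](OC(=O)c2ccccc2)[C@](O)(COC(C)=O)[C@H]1OS(=O)(=O)[O-] | intermediate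
10 | (1S,2S,3R,6S)-1-(acetoxymethyl)cyclohex-4-ene-1,2,3,6-tetrol 3,6-dibenzoate | O=C(c1ccccc1)O[C@@H]1C=C[C@H](OC(=O)c2ccccc2)[C@](O)(COC(C)=O)[C@H]1O | intermediate
11 | (1S,2S,3R,6S)-1-(hydroxymethyl)cyclohex-4-ene-1,2,3,6-tetrol 3,6-dibenzoate | O=C(O[C@H]1C=C[C@@H](OC(=O)c2ccccc2)[C@H](O)[C@@]1(O)CO)c1ccccc1 | target

**Totals and risks**

Total step count: 4. Longest linear sequence: 4 steps, from benzyl acetate 1 to 11.

The three steps most likely to fail are steps 2, 3 and 4.

Step 2 may epoxidise C4=C5 (directed by the C3–OH), give the β-epoxide, or aromatise the diene diol on the Lewis-acidic vanadium. The fallback sets out from 2 and comes back at 3. The less hindered C3–OH is silylated (TBSCl, imidazole, DMF, −20 °C) to give the C3 O-TBS ether of the diene diol F1. With C2–OH as the only director and the α face of C4=C5 now shielded, VO(acac)2/t-BuOOH gives the C3 O-TBS epoxy alcohol F2. Buffered fluoride (TBAF/AcOH, THF, 0 °C) then returns 3.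

Step 3 may fail through RuO4 attack on the ring alkene or loss of the vinyl oxirane. The fallback sets out from 3, avoids sulfur altogether and comes back at 10. A Mitsunobu reaction (PPh3, DIAD, 7, toluene, 0 °C) activates the allylic C3–OH of the cis-diol and displaces it with benzoate with inversion, giving the C3 β-benzoate epoxy alcohol F3. The free C2–OH then directs a Ti(OiPr)4/7 opening of the oxirane at C6 (2,3-epoxy alcohol C-3 opening, inversion) to give 10. Methanolic HCl, as in the last stage of step 4, gives 11.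

Step 4 may fail at the oxirane opening, through SN2′ attack, C7 acetate participation, or sluggish reaction next to the anionic sulfate. The fallback sets out from 3, reverses the order of the two C–O bond formations and comes back at 9. The oxirane of 3 is opened first under hydroxyl direction (Ti(OiPr)4, 7, CH2Cl2, rt) to give the C6 β-benzoate triol F4. The two secondary hydroxyls are closed with SOCl2/Et3N to the C2/C3 cyclic sulfite F5 and oxidised (RuCl3 cat., NaIO4) to the C2/C3 cyclic sulfate F6, leaving the tertiary C1–OH free. A single opening at allylic C3 with 6 (DMF, rt) then gives 9, which is finished with methanolic HCl as in step 4.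

**Further compounds**

F1 | step 2 | [(5S,6R)-5-(tert-butyldimethylsilyloxy)-6-hydroxycyclohexa-1,3-dien-1-yl]methyl acetate (C3 O-TBS ether of 2) | CC(C)(C)[Si](C)(C)O[C@H]1C=CC=C(COC(C)=O)[C@H]1O
F2 | step 2 | C3 O-TBS ether of 3 (C1–C6 α-epoxide, C2 α-OH) | CC(C)(C)[Si](C)(C)O[C@H]1C=C[C@H]2O[C@@]2(COC(C)=O)[C@H]1O
F3 | step 3 | C3 β-benzoate of the C1–C6 α-epoxy C2 α-alcohol, C7 acetate | O=C(c1ccccc1)O[C@@H]1C=C[C@H]2O[C@@]2(COC(C)=O)[C@H]1O
F4 | step 4 | C6 β-benzoate of 1-(acetoxymethyl)cyclohex-4-ene-1,2,3,6-tetrol with C1, C2 and C3 hydroxyls all α | O[C@H]1C=C[C@H](OC(=O)c2ccccc2)[C@](O)(COC(C)=O)[C@H]1O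
F5 | step 4 | C2/C3 cyclic sulfite of F4 (mixture at sulfur) | O=S1O[C@H]2C=C[C@H](OC(=O)c3ccccc3)[C@](O)(COC(C)=O)[C@H]2O1
F6 | step 4 | C2/C3 cyclic sulfate of F4 | O=S1(=O)O[C@H]2C=C[C@H](OC(=O)c3ccccc3)[C@](O)(COC(C)=O)[C@H]2O1
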